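The ten-membered ring holds an oxygenated C1–C10 unit and the Z-C4=C5 alkene, separated only by the C2–C3 bond. This is the 1,5 pattern that an oxy-Cope rearrangement leaves behind. The ring is therefore grown from a cyclohexane made of C5 to C10 and is not cyclised end to end. In one operation the key step makes C2–C3, breaks C5–C10, sets the Z alkene and puts oxygen on C1 of the resulting C1=C10 enolate. Its precursor is a cis-1-vinyl-2-isopropenylcyclohexanol with a C6/C7 acetonide and a C8 PMB ether, made from (−)-shikimic acid. Anti opening of a C5–C10 epoxide by an isopropenyl copper reagent fixes the cis relation. A phosphonate already carrying C13 closes the butenolide.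

Key step: step 12

Assumption: the SMILES string is taken as binding (1R,6R,8S,4Z; "6a" read as 6α). Germacrane numbering is used for every intermediate: shikimate C1, C2, C3, C4, C5, C6 and its carboxyl carbon become C10, C5, C6, C7, C8, C9 and C1. α is the face that carries O6 and O8 in the target.

Step 1
Reactants: 1 (−)-shikimic acid
Product: 3 methyl 3,4-O-isopropylideneshikimate, via methyl shikimate 2 (not isolated)
Conditions: MeOH, camphorsulfonic acid (cat.), reflux; evaporate; Me2C(OMe)2, acetone, rt
Reagents that add atoms: methanol, CO; 2,2-dimethoxypropane, COC(C)(C)OC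
Why: Fischer esterification followed by acid-catalysed transketalisation: only the cis pair O6/O7 (shikimate O3/O4) can span a five-membered acetonide, so the trans-placed 8β-hydroxyl stays free and no stereocentre is touched.

Step 2
Reactants: 3 methyl 3,4-O-isopropylideneshikimate
Product: 4 allylic alcohol (C10–CH2OH on the C5=C10 cyclohexene; O6α/O7α acetonide; free 8β-OH)
Conditions: i-Bu2AlH, CH2Cl2, −78 → 0 °C
Reagents that add atoms: none
Why: Two 1,2-hydride transfers from i-Bu2AlH reduce the conjugated ester to the allylic alcohol (ester reduction) while the alkene and the acetal are inert at low temperature.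

Step 3
Reactants: 4 allylic alcohol
Product: 5 primary TBS ether of 4 (free 8β-OH)
Conditions: TBSCl, imidazole, CH2Cl2, 0 °C
Reagents that add atoms: tert-butyldimethylsilyl chloride, CC(C)(C)[Si](C)(C)Cl
Why: Silyl ether formation with a bulky chlorosilane is much faster at the primary allylic hydroxyl than at the secondary, acetonide-flanked 8-hydroxyl.

Step 4
Reactants: 5 primary TBS ether
Product: 6 8-ketone
Conditions: Dess–Martin periodinane, CH2Cl2, 0 °C
Reagents that add atoms: none
Why: Dess–Martin oxidation runs without base or strong acid, so the β,γ-unsaturated ketone is not conjugated and O7 is not eliminated.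

Step 5
Reactants: 6 8-ketone
Product: 7 8α-alcohol (8-epimer of 5; O6, O7 and O8 all α)
Conditions: NaBH4, CeCl3·7H2O, MeOH, −78 °C
Reagents that add atoms: none
Why: Luche-type borohydride reduction: hydride reaches the carbonyl from the open convex β face, anti to the cis-fused acetonide and to the C7–O bond (Felkin–Anh), which sets the 8-hydroxyl α and so inverts C8 relative to shikimic acid.

Step 6
Reactants: 7 8α-alcohol
Product: 8 5α,10α-epoxide with free 8α-OH
Conditions: VO(acac)2 (cat.), t-BuOOH, CH2Cl2, 0 °C → rt
Reagents that add atoms: tert-butyl hydroperoxide, CC(C)(C)OO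
Why: Hydroxyl-directed vanadium-catalysed epoxidation: the homoallylic 8α-alkoxide binds vanadium and passes the peroxide oxygen to the α face of the electron-rich trisubstituted C5=C10 alkene, which sets C5 and C10 against the steric bias of the ring.

Step 7
Reactants: 8 epoxy alcohol
Product: 9 8-O-PMB ether of 8
Conditions: NaH, PMBCl, Bu4NI (cat.), DMF, 0 °C → rt
Reagents that add atoms: 4-methoxybenzyl chloride, COc1ccc(CCl)cc1
Why: Williamson ether synthesis; the 8α-alkoxide lies on the same face as the epoxide oxygen and therefore cannot open it from the rear.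

Step 8
Reactants: 9 epoxide PMB ether; 10 isopropenylmagnesium bromide
Product: 11 tertiary alcohol (5β-isopropenyl; 10α-OH; 10β-CH2OTBS)
Conditions: 10 (excess), CuI (cat.), THF, −30 °C → rt
Reagents that add atoms: isopropenylmagnesium bromide (10), CC(=C)[Mg]Br
Why: Copper-catalysed SN2 opening of the epoxide takes place at the secondary C5 and not at the fully substituted C10, from the β face anti to the breaking C5–O bond (trans-diaxial opening, Fürst–Plattner rule), so isopropenyl ends β, the 10-hydroxyl stays α, and isopropenyl and the C1 carbon are cis by mechanism.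

Step 9
Reactants: 11 tertiary alcohol
Product: 12 1,2-diol (10α-OH; 10β-CH2OH)
Conditions: TBAF, THF, 0 °C → rt
Reagents that add atoms: none
Why: Fluoride-driven cleavage of the Si–O bond frees the primary alcohol and leaves acetal, PMB ether and alkene untouched.

Step 10
Reactants: 12 1,2-diol
Product: 13 α-hydroxy aldehyde (10α-OH; 10β-CHO)
Conditions: IBX, DMSO, rt
Reagents that add atoms: none
Why: IBX oxidises the primary alcohol of a 1,2-diol to the α-hydroxy aldehyde without C–C cleavage, and the tertiary hydroxyl cannot be oxidised.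

Step 11
Reactants: 13 α-hydroxy aldehyde
Product: 14 cis-1-vinyl-2-isopropenylcyclohexanol (10β-vinyl; 10α-OH; 5β-isopropenyl; O6α/O7α acetonide; 8α-OPMB)
Conditions: MePPh3Br, KN(SiMe3)2, THF, 0 °C; then 13, −78 → 0 °C
Reagents that add atoms: methyltriphenylphosphonium bromide, C[P+](c1ccccc1)(c1ccccc1)c1ccccc1.[Br-]
Why: Wittig methylenation of an aldehyde that has no α-hydrogen, so the basic ylide can only deprotonate the tertiary hydroxyl reversibly, and C10 and C5 are not at risk.

Step 12
Reactants: 14 cis-1-vinyl-2-isopropenylcyclohexanol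
Product: 17 (4Z)-1β-hydroxy-10-oxo ten-membered ring carrying the O6α/O7α acetonide plus 8α-OPMB, via potassium alkoxide 15 (not isolated), via potassium enolate 16 (not isolated)
Conditions: KH, 18-crown-6, THF, 0 → 40 °C; solution cannulated into 2-(phenylsulfonyl)-3-phenyloxaziridine, THF, −78 °C; AcOH, −78 °C
Reagents that add atoms: 2-(phenylsulfonyl)-3-phenyloxaziridine, O=S(=O)(c1ccccc1)N1OC1c1ccccc1
Why: KH with 18-crown-6 gives the dissociated alkoxide 15, whose charge weakens C5–C10 and triggers a concerted suprafacial [3,3] shift through a chair of C3, C4, C5, C10, C1 and C2 (anionic oxy-Cope rearrangement); enolate formation makes it irreversible. The ten-membered ring is closed by ring enlargement, C2–C3 forming while C5–C10 breaks, so neither end-to-end cyclisation nor high dilution is involved; the closest known reactions are the alkoxide-accelerated rearrangements of 1,2-dialkenylcyclohexanols to cyclodec-5-enones whose regiodefined enolates are oxidised in the same flask (Davis hydroxylation). Alkene geometry: the cis pair must react with one group axial, and only the cyclohexane chair with axial vinyl and equatorial isopropenyl, O6 and O8 is accessible (the other chair sets isopropenyl axial and O6, O8 and O10 syn-axial); in it C5–C6 is axial on the pericyclic chair, so C6 ends cis to C3, which is Z-C4=C5. Site selectivity: the enolate exists only as C1=C10 and no proton source is present, so oxygen goes to C1 alone, while inverse addition at −78 °C and the acidic quench keep C9 from enolising and 8-OPMB from β-elimination. C1 is controlled by the ring: the oxaziridine can reach the enolate only from outside, and once the enolate plane has swung (H1 through the ring, fast at the rearrangement temperature) to place O10 on the open β face, away from C15 and the α-oxygens, the exposed face is expected to give the 1β (R) alcohol. This last point is the least secured element of the route and is covered by a fallback.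

Step 13
Reactants: 17 hydroxy ketone
Product: 18 1-O-TBDPS ether of 17
Conditions: TBDPSCl, imidazole, DMAP (cat.), DMF, rt
Reagents that add atoms: tert-butyldiphenylsilyl chloride, CC(C)(C)[Si](Cl)(c1ccccc1)c1ccccc1
Why: Silyl ether formation at the only free hydroxyl; TBDPS is chosen because it outlasts the later aqueous acid yet falls to fluoride.

Step 14
Reactants: 18 silyloxy ketone
Product: 19 10(14)-methylene compound
Conditions: Cp2TiMe2, toluene, 75 °C, dark
Reagents that add atoms: dimethyltitanocene Cp2TiMe2, C[Ti](C)(C1C=CC=C1)C1C=CC=C1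
Why: Petasis methylenation: the Cp2Ti=CH2 formed on heating is non-basic, so it converts the hindered ketone by [2+2] addition and cycloreversion without enolisation towards C9 (loss of 8-OPMB) or epimerisation of C1.

Step 15
Reactants: 19 10(14)-methylene compound
Product: 20 6α,7α-diol
Conditions: AcOH–THF–H2O, 45 °C
Reagents that add atoms: none
Why: Mild acid hydrolysis of the cyclic acetal; aqueous acetic acid is too weak to protonate the alkenes, ionise the allylic C6–O bond or cleave the TBDPS and PMB ethers.

Step 16
Reactants: 21 trimethyl 2-phosphonoacrylate; 22 4-methoxybenzyl alcohol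
Product: 23 methyl 2-(dimethoxyphosphoryl)-3-(4-methoxybenzyloxy)propanoate (racemic)
Conditions: DBU (cat.), THF, 0 °C → rt
Reagents that add atoms: 4-methoxybenzyl alcohol (22), COc1ccc(CO)cc1
Why: Base-catalysed oxa-Michael addition of the alcohol to the doubly activated alkene; the stabilised carbanion is protonated by more alcohol, which carries the chain (the new centre is racemic and is lost later).

Step 17
Reactants: 23 phosphono ester
Product: 24 2-(dimethoxyphosphoryl)-3-(4-methoxybenzyloxy)propanoic acid (racemic)
Conditions: Me3SnOH, ClCH2CH2Cl, 70 °C; 1 M HCl wash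
Reagents that add atoms: trimethyltin hydroxide, C[Sn](C)(C)O
Why: Me3SnOH cleaves the carboxylic methyl ester under essentially neutral conditions, which avoids the retro-Michael loss of the alkoxide that aqueous hydroxide could cause and spares the phosphonate esters.

Step 18
Reactants: 20 6α,7α-diol; 24 phosphono acid
Product: 25 6-O-phosphonopropanoate with free 7α-OH (epimers at the phosphonate carbon)
Conditions: DCC, DMAP (cat.), CH2Cl2, −20 → 0 °C
Reagents that add atoms: acid 24, OC(=O)C(COCc1ccc(OC)cc1)P(=O)(OC)OC
Why: Steglich esterification with one equivalent of a branched acid selects the outer allylic 6-hydroxyl, which is flanked by the flat C5, over the central 7-hydroxyl, which is crowded by C6 and by 8-OPMB; the C6–O bond is not broken, so C6 keeps its configuration.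

Step 19
Reactants: 25 hydroxy phosphonate ester
Product: 26 7-ketone
Conditions: Dess–Martin periodinane, CH2Cl2, 0 °C → rt
Reagents that add atoms: none
Why: Dess–Martin oxidation of the remaining secondary alcohol under neutral conditions leaves the acidic phosphonate and the epimerisable C6 and C8 centres alone.

Step 20
Reactants: 26 keto phosphonate
Product: 27 7(11)-en-12,6α-olide with 8α-OPMB, 13-OPMB and 1β-OTBDPS
Conditions: LiCl, i-Pr2NEt, MeCN, rt
Reagents that add atoms: none
Why: Intramolecular Horner–Wadsworth–Emmons reaction under Masamune–Roush conditions: the lithium-complexed phosphonate is deprotonated by a weak amine that does not enolise the ketone, closes the five-membered ring on C7 and loses phosphate to give the C7=C11 butenolide, any reversible loss of the β-alkoxide being drained by the irreversible olefination.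

Step 21
Reactants: 27 bis-PMB butenolide
Product: 28 8α,13-diol
Conditions: DDQ, CH2Cl2–pH 7 buffer, 0 °C
Reagents that add atoms: none
Why: Oxidative cleavage of both 4-methoxybenzyl ethers by DDQ through benzylic hydride abstraction; the resulting alcohols sit next to an electron-poor alkene and are not oxidised further.

Step 22
Reactants: 28 8α,13-diol
Product: 29 8α,13-diacetate 1-O-TBDPS ether
Conditions: Ac2O, pyridine, DMAP (cat.), CH2Cl2, 0 °C → rt
Reagents that add atoms: acetic anhydride, CC(=O)OC(C)=O
Why: DMAP-catalysed acetylation of the two free hydroxyl groups while O1 is still masked.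

Step 23
Reactants: 29 diacetate silyl ether
Product: 30 8α,13-diacetoxy-1β-hydroxygermacra-4,7(11),10(14)-trien-6α,12-olide
Conditions: TBAF–AcOH (1:1), THF, 0 °C → rt
Reagents that add atoms: none
Why: Fluoride cleaves the silyl ether, and buffering with acetic acid prevents acetate migration or hydrolysis and deprotonation of the butenolide at C6.

Compound list
1 | (−)-shikimic acid, (3R,4S,5R)-3,4,5-trihydroxycyclohex-1-ene-1-carboxylic acid | OC(=O)C1=C[C@@H](O)[C@@H](O)[C@H](O)C1 | starting material
2 | methyl shikimate | COC(=O)C1=C[C@@H](O)[C@@H](O)[C@H](O)C1 | intermediate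
3 | methyl 3,4-O-isopropylideneshikimate (O6α/O7α acetonide, 8β-OH) | COC(=O)C1=C[C@H]2OC(C)(C)O[C@H]2[C@H](O)C1 | intermediate
4 | allylic alcohol: C10–CH2OH, C5=C10, O6α/O7α acetonide, 8β-OH | OCC1=C[C@H]2OC(C)(C)O[C@H]2[C@H](O)C1 | intermediate
5 | primary TBS ether of 4 | CC(C)(C)[Si](C)(C)OCC1=C[C@H]2OC(C)(C)O[C@H]2[C@H](O)C1 | intermediate
6 | 8-ketone | CC(C)(C)[Si](C)(C)OCC1=C[C@H]2OC(C)(C)O[C@H]2C(=O)C1 | intermediate
7 | 8α-alcohol (O6, O7, O8 all α) | CC(C)(C)[Si](C)(C)OCC1=C[C@H]2OC(C)(C)O[C@H]2[C@@H](O)C1 | intermediate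
8 | 5α,10α-epoxide, free 8α-OH | CC(C)(C)[Si](C)(C)OC[C@@]12C[C@H](O)[C@@H]3OC(C)(C)O[C@@H]3[C@@H]1O2 | intermediate
9 | 5α,10α-epoxide, 8α-OPMB | CC(C)(C)[Si](C)(C)OC[C@@]12C[C@H](OCc4ccc(OC)cc4)[C@@H]3OC(C)(C)O[C@@H]3[C@@H]1O2 | intermediate
10 | isopropenylmagnesium bromide | CC(=C)[Mg]Br | starting material
11 | tertiary alcohol: 5β-isopropenyl, 10α-OH, 10β-CH2OTBS | CC(C)(C)[Si](C)(C)OC[C@@]1(O)C[C@H](OCc3ccc(OC)cc3)[C@@H]2OC(C)(C)O[C@@H]2[C@H]1C(C)=C | intermediate
12 | 1,2-diol: 10α-OH, 10β-CH2OH | OC[C@@]1(O)C[C@H](OCc3ccc(OC)cc3)[C@@H]2OC(C)(C)O[C@@H]2[C@H]1C(C)=C | intermediate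
13 | α-hydroxy aldehyde: 10α-OH, 10β-CHO | O=C[C@@]1(O)C[C@H](OCc3ccc(OC)cc3)[C@@H]2OC(C)(C)O[C@@H]2[C@H]1C(C)=C | intermediate
14 | cis-1-vinyl-2-isopropenylcyclohexanol: 10β-vinyl, 10α-OH, 5β-isopropenyl, O6α/O7α acetonide, 8α-OPMB | C=C[C@@]1(O)C[C@H](OCc3ccc(OC)cc3)[C@@H]2OC(C)(C)O[C@@H]2[C@H]1C(C)=C | intermediate
15 | potassium alkoxide of 14 | C=C[C@@]1([O-])C[C@H](OCc3ccc(OC)cc3)[C@@H]2OC(C)(C)O[C@@H]2[C@H]1C(C)=C.[K+] | intermediate
16 | potassium C1=C10 enolate of the (4Z) ten-membered ketone (O10 cis to C2) | [O-]/C1=C\CC/C(C)=C\[C@H]2OC(C)(C)O[C@H]2[C@@H](OCc3ccc(OC)cc3)C1.[K+] | intermediate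
17 | (1R,4Z)-1β-hydroxy-10-ketone, O6α/O7α acetonide, 8α-OPMB | O=C1C[C@H](OCc3ccc(OC)cc3)[C@@H]2OC(C)(C)O[C@@H]2/C=C(/C)CC[C@H]1O | intermediate
18 | 1-O-TBDPS ether of 17 | O=C1C[C@H](OCc3ccc(OC)cc3)[C@@H]2OC(C)(C)O[C@@H]2/C=C(/C)CC[C@H]1O[Si](c4ccccc4)(c5ccccc5)C(C)(C)C | intermediate
19 | 10(14)-methylene compound | C=C1C[C@H](OCc3ccc(OC)cc3)[C@@H]2OC(C)(C)O[C@@H]2/C=C(/C)CC[C@H]1O[Si](c4ccccc4)(c5ccccc5)C(C)(C)C | intermediate
20 | 6α,7α-diol | C=C1C[C@H](OCc2ccc(OC)cc2)[C@H](O)[C@H](O)/C=C(/C)CC[C@H]1O[Si](c3ccccc3)(c4ccccc4)C(C)(C)C | intermediate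
21 | trimethyl 2-phosphonoacrylate | C=C(C(=O)OC)P(=O)(OC)OC | starting material
22 | 4-methoxybenzyl alcohol | COc1ccc(CO)cc1 | starting material
23 | methyl 2-(dimethoxyphosphoryl)-3-(4-methoxybenzyloxy)propanoate (racemic) | COC(=O)C(COCc1ccc(OC)cc1)P(=O)(OC)OC | intermediate
24 | 2-(dimethoxyphosphoryl)-3-(4-methoxybenzyloxy)propanoic acid (racemic) | OC(=O)C(COCc1ccc(OC)cc1)P(=O)(OC)OC | intermediate
25 | 6-O-phosphonopropanoate, free 7α-OH (epimers at the phosphonate carbon) | C=C1C[C@H](OCc2ccc(OC)cc2)[C@H](O)[C@H](OC(=O)C(COCc2ccc(OC)cc2)P(=O)(OC)OC)/C=C(/C)CC[C@H]1O[Si](c3ccccc3)(c4ccccc4)C(C)(C)C | intermediate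
26 | 7-ketone of 25 | C=C1C[C@H](OCc2ccc(OC)cc2)C(=O)[C@H](OC(=O)C(COCc2ccc(OC)cc2)P(=O)(OC)OC)/C=C(/C)CC[C@H]1O[Si](c3ccccc3)(c4ccccc4)C(C)(C)C | intermediate
27 | 7(11)-en-12,6α-olide, 8α-OPMB, 13-OPMB, 1β-OTBDPS | C=C1C[C@H](OCc3ccc(OC)cc3)C2=C(COCc3ccc(OC)cc3)C(=O)O[C@@H]2/C=C(/C)CC[C@H]1O[Si](c4ccccc4)(c5ccccc5)C(C)(C)C | intermediate
28 | 8α,13-diol, 1β-OTBDPS | C=C1C[C@H](O)C2=C(CO)C(=O)O[C@@H]2/C=C(/C)CC[C@H]1O[Si](c4ccccc4)(c5ccccc5)C(C)(C)C | intermediate
29 | 8α,13-diacetate, 1β-OTBDPS | C=C1C[C@H](OC(C)=O)C2=C(COC(C)=O)C(=O)O[C@@H]2/C=C(/C)CC[C@H]1O[Si](c4ccccc4)(c5ccccc5)C(C)(C)C | intermediate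
30 | 8α,13-diacetoxy-1β-hydroxygermacra-4,7(11),10(14)-trien-6α,12-olide | C=C1C[C@H](OC(C)=O)C2=C(COC(C)=O)C(=O)O[C@@H]2/C=C(/C)CC[C@H]1O | target

Total step count: 23. Longest linear sequence: 21 (steps 1–15 and 18–23; steps 16 and 17 form the side branch).

Steps most likely to fail

Step 12 (key step).
- **Process at risk:** delivery of oxygen to the wrong face of C1. The enolate leaves the pericyclic chair with O10 on the α face. If it is oxidised before, or in preference to, the swing of the enolate plane, the oxaziridine meets the face that leads to the 1α configuration. Leakage to the E alkene through the other cyclohexane chair is the lesser worry.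
- **Fallback (C1 set by a reagent, not by ring conformation):** it sets out from 14. The same rearrangement and hydroxylation is run without regard to C1. The 1α-hydroxy ketone F1 (alone or mixed with 17) is methylenated with excess Cp2TiMe2 to the 1α-hydroxy-10(14)-methylene compound F2. This is oxidised with Dess–Martin periodinane to the cross-conjugated 10(14)-en-1-one F3. Reduction with catecholborane and the (S)-methyl oxazaborolidine (Corey–Bakshi–Shibata reduction, the alkenyl side acting as the large group) gives the 1β-hydroxy-10(14)-methylene compound F4. Silylation with TBDPSCl and imidazole brings the material back to the route at 19.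

Step 6.
- **Process at risk:** loss of facial control. The α face that the vanadium-bound peroxide must reach is the concave one below the acetonide, so undirected epoxidation of the β face may compete.
- **Fallback (oxygen delivered through a covalent tether):** it sets out from 7, which Boc2O and DMAP convert into the 8-O-tert-butyl carbonate F5. IBr in toluene at −80 °C forms the β-iodonium ion, which the carbonate carbonyl opens at C10 from the α face. This gives the 5β-iodo 8α,10α-cyclic carbonate F6 (iodocarbonate cyclisation). K2CO3 in MeOH cleaves the carbonate, and the freed 10α-alkoxide displaces the anti iodide, which returns to the route at 8.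

Step 18.
- **Process at risk:** poor discrimination between the two hydroxyl groups, or migration of the acyl group from O6 to O7.
- **Fallback (oxidise first, acylate last):** it sets out from 20. One equivalent of TESCl with imidazole at −20 °C gives the 6-O-TES ether F7. Silylation responds more strongly to crowding than acylation, and missilylated material can be returned to 20 with fluoride. Dess–Martin oxidation gives the 6-O-TES 7-ketone F8. Pyridine-buffered HF·pyridine frees the 6α-hydroxy 7-ketone F9. F9 has a single hydroxyl group and is esterified at once with 24 (DCC, DMAP) to forestall ketol isomerisation. This rejoins the route at 26.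

Further compounds
F1 | step 12 | 1α-hydroxy ketone (C1 epimer of 17) | O=C1C[C@H](OCc3ccc(OC)cc3)[C@@H]2OC(C)(C)O[C@@H]2/C=C(/C)CC[C@@H]1O
F2 | step 12 | 1α-hydroxy-10(14)-methylene compound | C=C1C[C@H](OCc3ccc(OC)cc3)[C@@H]2OC(C)(C)O[C@@H]2/C=C(/C)CC[C@@H]1O
F3 | step 12 | 10(14)-en-1-one | C=C1C[C@H](OCc3ccc(OC)cc3)[C@@H]2OC(C)(C)O[C@@H]2/C=C(/C)CCC1=O
F4 | step 12 | 1β-hydroxy-10(14)-methylene compound | C=C1C[C@H](OCc3ccc(OC)cc3)[C@@H]2OC(C)(C)O[C@@H]2/C=C(/C)CC[C@H]1O
F5 | step 6 | 8-O-tert-butyl carbonate of 7 | CC(C)(C)[Si](C)(C)OCC1=C[C@H]2OC(C)(C)O[C@H]2[C@@H](OC(=O)OC(C)(C)C)C1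
F6 | step 6 | 5β-iodo 8α,10α-cyclic carbonate | CC(C)(C)[Si](C)(C)OC[C@@]1(OC(=O)O2)C[C@H]2[C@@H]3OC(C)(C)O[C@@H]3[C@H]1I
F7 | step 18 | 6-O-TES ether of 20 | C=C1C[C@H](OCc2ccc(OC)cc2)[C@H](O)[C@H](O[Si](CC)(CC)CC)/C=C(/C)CC[C@H]1O[Si](c3ccccc3)(c4ccccc4)C(C)(C)C
F8 | step 18 | 6-O-TES 7-ketone | C=C1C[C@H](OCc2ccc(OC)cc2)C(=O)[C@H](O[Si](CC)(CC)CC)/C=C(/C)CC[C@H]1O[Si](c3ccccc3)(c4ccccc4)C(C)(C)C
F9 | step 18 | 6α-hydroxy 7-ketone | C=C1C[C@H](OCc2ccc(OC)cc2)C(=O)[C@H](O)/C=C(/C)CC[C@H]1O[Si](c3ccccc3)(c4ccccc4)C(C)(C)C
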